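**Retrosynthetic overview**

1. Locants: oxane O1, C2 (aryl), C3 (chain C8–C10), C4, C5 (carbinol carbon C7), C6. The plan rests on the O1–C2(aryl)–C3(chain)–C4H2 segment of the oxane with C2 and C3 cis, which is the imprint of a Z-alkenylarene added across O1 and C4 of the 1-oxadiene O1=C6–C5(CO2Me)=C4H2.
2. Disconnections, backwards: C7–aryl (Grignard addition to the C5 aldehyde), C9=C10 (Julia–Kocienski olefination), the two C–H bonds at C5 and C6 (hydrogenation), then O1–C2 and C3–C4 together (hetero-Diels–Alder addition), and C4=C5 (Knoevenagel condensation with formaldehyde).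
3. Ring order: the oxane is the only ring made; it closes in step 5 as a 3,4-dihydro-2H-pyran and is saturated in step 6.
4. The oxadiene is activated at one point (formyl oxygen) by a chiral trivalent chromium Schiff-base complex, because two-point chelation of the 1,3-dicarbonyl would hold O1=C6 s-trans to C5=C4. The arene carries an acetoxy group (weak donor) and the chain a benzyl ether.
5. Stereocontrol: C2/C3 from the Z alkene and the catalyst, C5 from the face of hydrogenation, C7 from magnesium chelation, C9=C10 from the olefination.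

Key step: step 5

Remark: stereodescriptors of oxanes use the locants above; TBS = tert-butyldimethylsilyl, PT = 1-phenyl-1H-tetrazol-5-yl.
Assumption: the sense of induction of the chromium catalyst with this new pair of partners cannot be derived from precedent; the antipode of cis-1-aminoindan-2-ol in the ligand that gives (2R,3R)-10 is to be fixed in a pilot run, and the route is written for that antipode.

**Route**

Step 1
Reactants: 1 4-iodophenol
Product: 2 4-iodophenyl acetate
Conditions: Ac2O, Et3N, DMAP (cat.), CH2Cl2, 0 °C to rt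
Reagents that add atoms: acetic anhydride, CC(=O)OC(C)=O
Why: DMAP-catalysed O-acylation of a phenol; the acetoxy group is the weak donor wanted on the arene in step 5.

Step 2
Reactants: 2 4-iodophenyl acetate; 3 4-(benzyloxy)but-1-yne
Product: 4 4-[4-(benzyloxy)but-1-yn-1-yl]phenyl acetate
Conditions: PdCl2(PPh3)2 (2 mol%), CuI (4 mol%), Et3N, THF, rt
Reagents that add atoms: none
Why: Sonogashira coupling of an aryl iodide with a terminal alkyne runs at room temperature, where the aryl acetate and the benzyl ether are inert.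

Step 3
Reactants: 4 4-[4-(benzyloxy)but-1-yn-1-yl]phenyl acetate
Product: 5 4-[(Z)-4-(benzyloxy)but-1-en-1-yl]phenyl acetate
Conditions: H2 (1 atm), Pd/CaCO3–Pb(OAc)2, quinoline, EtOAc, rt, stopped after one equivalent of H2
Reagents that add atoms: none
Why: Lindlar semi-hydrogenation delivers both hydrogens to one face of the alkyne on the poisoned palladium surface, which should give the Z alkene and leave the benzyl ether intact.

Step 4
Reactants: 6 methyl 3,3-dimethoxypropanoate
Product: 7 methyl 3-oxopropanoate (aldehyde/enol mixture, kept as a dried CH2Cl2 solution and used at once)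
Conditions: 2 M aq. HCl, THF, 0 °C to rt; extraction into CH2Cl2, Na2SO4
Reagents that add atoms: water, O
Why: acid-catalysed acetal hydrolysis; the aldehyde is not stored because it condenses with itself.

Step 5
Reactants: 7 methyl 3-oxopropanoate; 8 formaldehyde (used as paraformaldehyde); 5 4-[(Z)-4-(benzyloxy)but-1-en-1-yl]phenyl acetate
Product: 10 methyl (2R,3R)-2-(4-acetoxyphenyl)-3-[2-(benzyloxy)ethyl]-3,4-dihydro-2H-pyran-5-carboxylate (C2-aryl and C3-chain cis), via methyl 2-formylacrylate 9 (not isolated)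
Conditions: 5 (1 equiv), 8 (2 equiv), CrCl(L) (10 mol%; L = doubly deprotonated Schiff base of 3-(1-adamantyl)-2-hydroxy-5-methylbenzaldehyde and cis-1-aminoindan-2-ol), powdered 4 Å MS, CH2Cl2, 0 °C to rt; 7 (2 equiv) added over 10 h
Reagents that add atoms: none
Why: Proposed new method: the enol of 7 adds to formaldehyde and loses water on the sieves (Knoevenagel condensation) to give 9, whose formyl oxygen binds the single labile site of the trivalent chromium centre on the side away from C5, so that O1=C6–C5=C4 can be s-cis and the ester stays unbound, whereas a chelating Lewis acid such as a divalent copper bis(oxazoline) would tie both carbonyl oxygens together, lock the oxadiene s-trans and divert the alkene to [2+2] closure through C5. The closest known reaction types are the inverse-demand hetero-Diels–Alder addition of α,β-unsaturated aldehydes to enol ethers under chromium Schiff-base catalysts of this kind and the uncatalysed three-component reaction of 1,3-dicarbonyls, formaldehyde and styrenes; new here are the doubly activated enal and a Z-alkenylarene as the 2π partner. The dihydropyran ring closes by a concerted, asynchronous [4+2] cycloaddition in which the non-benzylic alkene carbon (C3) bonds to the electrophilic C4 ahead of the C2–O1 bond. C2 and C3 come out cis because both bonds form on one face of the Z alkene (substrate geometry), and their absolute configuration is set by the catalyst, which screens one face of the bound oxadiene while the aryl group lies endo. The step needs regioselectivity (given by the polarisation of both partners), stereospecificity (the acetoxy-substituted arene is too weak a donor to support a free, rotating benzylic cation, and the ether and ester oxygens of 5 are poor internal nucleophiles) and enantioface selection (catalyst, with the racemic background reaction held down by low temperature and a low stationary concentration of 9).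

Step 6
Reactants: 10 methyl (2R,3R)-2-(4-acetoxyphenyl)-3-[2-(benzyloxy)ethyl]-3,4-dihydro-2H-pyran-5-carboxylate
Product: 11 methyl (2R,3R,5R)-2-(4-acetoxyphenyl)-3-(2-hydroxyethyl)oxane-5-carboxylate (all-cis)
Conditions: H2 (4 bar), 10% Pd/C, EtOAc–EtOH, rt
Reagents that add atoms: none
Why: heterogeneous catalytic hydrogenation adds H2 to the α face of C5=C6, because the β face is covered by the cis C2-aryl and C3-chain groups (one of them pseudoaxial in either half-chair), which should set C5 with the ester cis to both; the same catalyst hydrogenolyses the benzyl ether, and the neutral medium spares the ring C2–O1 bond.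

Step 7
Reactants: 11 methyl (2R,3R,5R)-2-(4-acetoxyphenyl)-3-(2-hydroxyethyl)oxane-5-carboxylate
Product: 12 methyl (2R,3R,5R)-2-(4-acetoxyphenyl)-3-[2-(PT-sulfanyl)ethyl]oxane-5-carboxylate
Conditions: 1-phenyl-1H-tetrazole-5-thiol, PPh3, DIAD, THF, 0 °C to rt
Reagents that add atoms: 1-phenyl-1H-tetrazole-5-thiol, Sc1nnnn1-c1ccccc1
Why: Mitsunobu thioetherification of the primary C9 alcohol by the acidic thiol; no stereocentre is involved.

Step 8
Reactants: 12 methyl (2R,3R,5R)-2-(4-acetoxyphenyl)-3-[2-(PT-sulfanyl)ethyl]oxane-5-carboxylate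
Product: 13 methyl (2R,3R,5R)-2-(4-hydroxyphenyl)-3-[2-(PT-sulfanyl)ethyl]oxane-5-carboxylate
Conditions: pyrrolidine (3 equiv), CH2Cl2, rt
Reagents that add atoms: none
Why: aminolysis of the aryl acetate by a secondary amine that is too weak a base to epimerise the C5 ester; the phenol is released only now, when O1 is an ordinary ether oxygen and a phenoxide para to C2 can no longer expel it as a vinylogous carboxylate to give a quinone methide.

Step 9
Reactants: 13 methyl (2R,3R,5R)-2-(4-hydroxyphenyl)-3-[2-(PT-sulfanyl)ethyl]oxane-5-carboxylate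
Product: 14 methyl (2R,3R,5R)-2-[4-(TBS-oxy)phenyl]-3-[2-(PT-sulfanyl)ethyl]oxane-5-carboxylate
Conditions: TBSCl, imidazole, CH2Cl2, rt
Reagents that add atoms: tert-butyldimethylsilyl chloride, CC(C)(C)[Si](C)(C)Cl
Why: silylation of the phenol gives an aryl silyl ether that withstands KN(SiMe3)2, iBu2AlH and the Grignard reagent of the later steps, which the acetate would not.

Step 10
Reactants: 14 methyl (2R,3R,5R)-2-[4-(TBS-oxy)phenyl]-3-[2-(PT-sulfanyl)ethyl]oxane-5-carboxylate
Product: 15 methyl (2R,3R,5R)-2-[4-(TBS-oxy)phenyl]-3-[2-(PT-sulfonyl)ethyl]oxane-5-carboxylate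
Conditions: 30% H2O2, (NH4)6Mo7O24·4H2O (10 mol%), EtOH, 0 °C to rt
Reagents that add atoms: hydrogen peroxide, OO
Why: molybdate-catalysed oxidation of the thioether to the sulfone through the sulfoxide; ester, aryl silyl ether and ring ether are inert to the peroxomolybdate.

Step 11
Reactants: 15 methyl (2R,3R,5R)-2-[4-(TBS-oxy)phenyl]-3-[2-(PT-sulfonyl)ethyl]oxane-5-carboxylate; 16 4-(TBS-oxy)benzaldehyde
Product: 17 methyl (2R,3S,5R)-2-[4-(TBS-oxy)phenyl]-3-{(E)-3-[4-(TBS-oxy)phenyl]prop-2-en-1-yl}oxane-5-carboxylate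
Conditions: KN(SiMe3)2 (1.05 equiv), DME, −60 °C; then 16, −60 °C to rt
Reagents that add atoms: none
Why: Julia–Kocienski olefination, in which the metalated alkyl tetrazolyl sulfone adds to the aromatic aldehyde and Smiles rearrangement with loss of SO2 and the tetrazololate should give the conjugated E alkene (aryl aldehydes favour E); the sulfone is far more acidic than C5–H, so C5 is not touched.

Step 12
Reactants: 17 methyl (2R,3S,5R)-2-[4-(TBS-oxy)phenyl]-3-{(E)-3-[4-(TBS-oxy)phenyl]prop-2-en-1-yl}oxane-5-carboxylate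
Product: 18 [(2R,3S,5S)-2-[4-(TBS-oxy)phenyl]-3-{(E)-3-[4-(TBS-oxy)phenyl]prop-2-en-1-yl}oxan-5-yl]methanol
Conditions: iBu2AlH (2.5 equiv), CH2Cl2, −78 to 0 °C; aq. potassium sodium tartrate work-up
Reagents that add atoms: none
Why: reduction of the ester to the primary alcohol by the aluminium hydride under non-basic conditions, so C5 keeps its configuration (its descriptor changes only through the change of priorities).

Step 13
Reactants: 18 [(2R,3S,5S)-2-[4-(TBS-oxy)phenyl]-3-{(E)-3-[4-(TBS-oxy)phenyl]prop-2-en-1-yl}oxan-5-yl]methanol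
Product: 19 (2R,3S,5R)-2-[4-(TBS-oxy)phenyl]-3-{(E)-3-[4-(TBS-oxy)phenyl]prop-2-en-1-yl}oxane-5-carbaldehyde
Conditions: Dess–Martin periodinane, pyridine, CH2Cl2, 0 °C; filtered and used at once
Reagents that add atoms: none
Why: Dess–Martin oxidation in a buffered, non-basic medium, so that the all-cis aldehyde, which is the less stable C5 epimer, is not equilibrated.

Step 14
Reactants: 19 (2R,3S,5R)-2-[4-(TBS-oxy)phenyl]-3-{(E)-3-[4-(TBS-oxy)phenyl]prop-2-en-1-yl}oxane-5-carbaldehyde; 20 (4-bromophenoxy)(tert-butyl)dimethylsilane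
Product: 22 (R)-[4-(TBS-oxy)phenyl][(2R,3S,5R)-2-[4-(TBS-oxy)phenyl]-3-{(E)-3-[4-(TBS-oxy)phenyl]prop-2-en-1-yl}oxan-5-yl]methanol, via aryl Grignard reagent 21 (not isolated)
Conditions: 20, Mg, Et2O, reflux; then added to 19 premixed with MgBr2·OEt2 (2 equiv) in CH2Cl2, −78 °C
Reagents that add atoms: none
Why: chelation-controlled Grignard addition to a β-alkoxy aldehyde, in which magnesium bridges the formyl oxygen and O1 (formyl group axial) and the aryl group attacks the Si face of C7, on the side of C5–H and C6 and away from C4 and the syn-axial C3 chain, which should give the 7R carbinol.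

Step 15
Reactants: 22 (R)-[4-(TBS-oxy)phenyl][(2R,3S,5R)-2-[4-(TBS-oxy)phenyl]-3-{(E)-3-[4-(TBS-oxy)phenyl]prop-2-en-1-yl}oxan-5-yl]methanol
Product: 23 (R)-(4-hydroxyphenyl)[(2R,3S,5R)-2-(4-hydroxyphenyl)-3-[(E)-3-(4-hydroxyphenyl)prop-2-en-1-yl]oxan-5-yl]methanol (CNP0182155.1)
Conditions: Bu4NF–AcOH (1:1, 4 equiv), THF, 0 °C to rt
Reagents that add atoms: none
Why: fluoride cleaves the three aryl silyl ethers, and the acetic acid buffer keeps the p-hydroxybenzylic alcohol and ether from base-induced quinone methide formation.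

**Compound list** (oxane locants as in the remark)

1 | 4-iodophenol | Oc1ccc(I)cc1 | starting material
2 | 4-iodophenyl acetate | CC(=O)Oc1ccc(I)cc1 | intermediate
3 | 4-(benzyloxy)but-1-yne | C#CCCOCc1ccccc1 | starting material
4 | 4-[4-(benzyloxy)but-1-yn-1-yl]phenyl acetate | CC(=O)Oc1ccc(cc1)C#CCCOCc1ccccc1 | intermediate
5 | 4-[(Z)-4-(benzyloxy)but-1-en-1-yl]phenyl acetate | CC(=O)Oc1ccc(cc1)/C=C\CCOCc1ccccc1 | intermediate
6 | methyl 3,3-dimethoxypropanoate | COC(OC)CC(=O)OC | starting material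
7 | methyl 3-oxopropanoate | COC(=O)CC=O | intermediate
8 | formaldehyde (used as paraformaldehyde) | C=O | starting material
9 | methyl 2-formylacrylate (methyl 2-formylprop-2-enoate) | COC(=O)C(=C)C=O | intermediate
10 | methyl (2R,3R)-2-(4-acetoxyphenyl)-3-[2-(benzyloxy)ethyl]-3,4-dihydro-2H-pyran-5-carboxylate | c1ccccc1COCC[C@H]2CC(C(=O)OC)=CO[C@H]2c2ccc(OC(C)=O)cc2 | intermediate
11 | methyl (2R,3R,5R)-2-(4-acetoxyphenyl)-3-(2-hydroxyethyl)oxane-5-carboxylate | OCC[C@H]1C[C@@H](C(=O)OC)CO[C@H]1c1ccc(OC(C)=O)cc1 | intermediate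
12 | methyl (2R,3R,5R)-2-(4-acetoxyphenyl)-3-{2-[(1-phenyl-1H-tetrazol-5-yl)sulfanyl]ethyl}oxane-5-carboxylate | c1ccccc1-n1nnnc1SCC[C@H]2C[C@@H](C(=O)OC)CO[C@H]2c2ccc(OC(C)=O)cc2 | intermediate
13 | methyl (2R,3R,5R)-2-(4-hydroxyphenyl)-3-{2-[(1-phenyl-1H-tetrazol-5-yl)sulfanyl]ethyl}oxane-5-carboxylate | c1ccccc1-n1nnnc1SCC[C@H]2C[C@@H](C(=O)OC)CO[C@H]2c2ccc(O)cc2 | intermediate
14 | methyl (2R,3R,5R)-2-[4-(tert-butyldimethylsilyloxy)phenyl]-3-{2-[(1-phenyl-1H-tetrazol-5-yl)sulfanyl]ethyl}oxane-5-carboxylate | c1ccccc1-n1nnnc1SCC[C@H]2C[C@@H](C(=O)OC)CO[C@H]2c2ccc(O[Si](C)(C)C(C)(C)C)cc2 | intermediate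
15 | methyl (2R,3R,5R)-2-[4-(tert-butyldimethylsilyloxy)phenyl]-3-{2-[(1-phenyl-1H-tetrazol-5-yl)sulfonyl]ethyl}oxane-5-carboxylate | c1ccccc1-n1nnnc1S(=O)(=O)CC[C@H]2C[C@@H](C(=O)OC)CO[C@H]2c2ccc(O[Si](C)(C)C(C)(C)C)cc2 | intermediate
16 | 4-(tert-butyldimethylsilyloxy)benzaldehyde | O=Cc1ccc(O[Si](C)(C)C(C)(C)C)cc1 | starting material
17 | methyl (2R,3S,5R)-2-[4-(tert-butyldimethylsilyloxy)phenyl]-3-{(E)-3-[4-(tert-butyldimethylsilyloxy)phenyl]prop-2-en-1-yl}oxane-5-carboxylate | CC(C)(C)[Si](C)(C)Oc1ccc(/C=C/C[C@H]2C[C@@H](C(=O)OC)CO[C@H]2c2ccc(O[Si](C)(C)C(C)(C)C)cc2)cc1 | intermediate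
18 | [(2R,3S,5S)-2-[4-(tert-butyldimethylsilyloxy)phenyl]-3-{(E)-3-[4-(tert-butyldimethylsilyloxy)phenyl]prop-2-en-1-yl}oxan-5-yl]methanol | CC(C)(C)[Si](C)(C)Oc1ccc(/C=C/C[C@H]2C[C@@H](CO)CO[C@H]2c2ccc(O[Si](C)(C)C(C)(C)C)cc2)cc1 | intermediate
19 | (2R,3S,5R)-2-[4-(tert-butyldimethylsilyloxy)phenyl]-3-{(E)-3-[4-(tert-butyldimethylsilyloxy)phenyl]prop-2-en-1-yl}oxane-5-carbaldehyde | CC(C)(C)[Si](C)(C)Oc1ccc(/C=C/C[C@H]2C[C@@H](C=O)CO[C@H]2c2ccc(O[Si](C)(C)C(C)(C)C)cc2)cc1 | intermediate
20 | (4-bromophenoxy)(tert-butyl)dimethylsilane | Brc1ccc(O[Si](C)(C)C(C)(C)C)cc1 | starting material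
21 | [4-(tert-butyldimethylsilyloxy)phenyl]magnesium bromide | Br[Mg]c1ccc(O[Si](C)(C)C(C)(C)C)cc1 | intermediate
22 | (R)-[4-(tert-butyldimethylsilyloxy)phenyl][(2R,3S,5R)-2-[4-(tert-butyldimethylsilyloxy)phenyl]-3-{(E)-3-[4-(tert-butyldimethylsilyloxy)phenyl]prop-2-en-1-yl}oxan-5-yl]methanol | CC(C)(C)[Si](C)(C)Oc1ccc(/C=C/C[C@H]2C[C@@H]([C@@H](O)c3ccc(O[Si](C)(C)C(C)(C)C)cc3)CO[C@H]2c2ccc(O[Si](C)(C)C(C)(C)C)cc2)cc1 | intermediate
23 | (R)-(4-hydroxyphenyl)[(2R,3S,5R)-2-(4-hydroxyphenyl)-3-[(E)-3-(4-hydroxyphenyl)prop-2-en-1-yl]oxan-5-yl]methanol | Oc1ccc(/C=C/C[C@H]2C[C@@H]([C@@H](O)c3ccc(O)cc3)CO[C@H]2c2ccc(O)cc2)cc1 | target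

**Step count and risks**

Total step count: 15. Longest linear sequence: 14 steps (steps 1–3 and 5–15 from 4-iodophenol); step 4 is a one-step side branch.

Steps most likely to fail:

1. Step 5. The chiral chromium complex may fail to outrun the uncatalysed addition, or may be sequestered by the chelating enol of 7, so that enantioface selection is lost; a stepwise addition would also erode the cis relationship. Fallback (known chemistry), setting out from 5, 7 and 8: the three components are combined without a chiral Lewis acid (ethylenediammonium diacetate cat., toluene, 60 °C) in the known three-component Knoevenagel/hetero-Diels–Alder reaction to give the racemic cis-dihydropyran F1. Its enantiomers are separated by preparative chromatography on a chiral stationary phase (cellulose tris(3,5-dimethylphenylcarbamate)), and the (2R,3R) enantiomer is 10, where the route is rejoined.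

2. Step 6. Hydrogen may be delivered in part to the β face of C5=C6, so that the configuration at C5 is not controlled. Fallback, setting out from 10: the hydrogenation product containing the C5 epimer of 11 F2 is taken through steps 7 to 11 unchanged, which gives in turn the C5 epimer of 12 F3, the C5 epimer of 13 F4, the C5 epimer of 14 F5, the C5 epimer of 15 F6 and the C5 epimer of 17 F7. The ester F7, alone or mixed with 17, is deprotonated with LiN(iPr)2 in THF at −78 °C to the lithium ester enolate F8. Kinetic protonation of this exocyclic enolate with 2,6-di-tert-butylphenol at −78 °C, from the α direction anti to the C3 chain, should converge both epimers on 17, where the route is rejoined.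

3. Step 14. Addition may proceed through a non-chelated conformer (formyl group equatorial) with poor facial selectivity at C7. Fallback, setting out from the product mixture of step 14: the mixture of 22 and the C7 epimer of 22 F9 is oxidised with Dess–Martin periodinane to the aryl ketone F10, which is reduced with BH3·SMe2 and 2-methyl-CBS-oxazaborolidine, using the enantiomer that gives the 7R carbinol, in THF at −20 °C (Corey–Bakshi–Shibata reduction, aryl as the large group). C7 is then set by the reagent, and the route is rejoined at 22.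

Further compounds
F1 | step 5 | racemic methyl cis-2-(4-acetoxyphenyl)-3-[2-(benzyloxy)ethyl]-3,4-dihydro-2H-pyran-5-carboxylate (1:1 mixture of the 2R,3R and 2S,3S enantiomers) | c1ccccc1COCC[C@H]2CC(C(=O)OC)=CO[C@H]2c2ccc(OC(C)=O)cc2.c1ccccc1COCC[C@@H]2CC(C(=O)OC)=CO[C@@H]2c2ccc(OC(C)=O)cc2
F2 | step 6 | methyl (2R,3R,5S)-2-(4-acetoxyphenyl)-3-(2-hydroxyethyl)oxane-5-carboxylate | OCC[C@H]1C[C@H](C(=O)OC)CO[C@H]1c1ccc(OC(C)=O)cc1
F3 | step 6 | methyl (2R,3R,5S)-2-(4-acetoxyphenyl)-3-{2-[(1-phenyl-1H-tetrazol-5-yl)sulfanyl]ethyl}oxane-5-carboxylate | c1ccccc1-n1nnnc1SCC[C@H]2C[C@H](C(=O)OC)CO[C@H]2c2ccc(OC(C)=O)cc2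
F4 | step 6 | methyl (2R,3R,5S)-2-(4-hydroxyphenyl)-3-{2-[(1-phenyl-1H-tetrazol-5-yl)sulfanyl]ethyl}oxane-5-carboxylate | c1ccccc1-n1nnnc1SCC[C@H]2C[C@H](C(=O)OC)CO[C@H]2c2ccc(O)cc2
F5 | step 6 | methyl (2R,3R,5S)-2-[4-(tert-butyldimethylsilyloxy)phenyl]-3-{2-[(1-phenyl-1H-tetrazol-5-yl)sulfanyl]ethyl}oxane-5-carboxylate | c1ccccc1-n1nnnc1SCC[C@H]2C[C@H](C(=O)OC)CO[C@H]2c2ccc(O[Si](C)(C)C(C)(C)C)cc2
F6 | step 6 | methyl (2R,3R,5S)-2-[4-(tert-butyldimethylsilyloxy)phenyl]-3-{2-[(1-phenyl-1H-tetrazol-5-yl)sulfonyl]ethyl}oxane-5-carboxylate | c1ccccc1-n1nnnc1S(=O)(=O)CC[C@H]2C[C@H](C(=O)OC)CO[C@H]2c2ccc(O[Si](C)(C)C(C)(C)C)cc2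
F7 | step 6 | methyl (2R,3S,5S)-2-[4-(tert-butyldimethylsilyloxy)phenyl]-3-{(E)-3-[4-(tert-butyldimethylsilyloxy)phenyl]prop-2-en-1-yl}oxane-5-carboxylate | CC(C)(C)[Si](C)(C)Oc1ccc(/C=C/C[C@H]2C[C@H](C(=O)OC)CO[C@H]2c2ccc(O[Si](C)(C)C(C)(C)C)cc2)cc1
F8 | step 6 | lithium enolate of 17 at C5/C7 (2R,3S; enolate geometry not defined) | CC(C)(C)[Si](C)(C)Oc1ccc(/C=C/C[C@H]2CC(=C(OC)O[Li])CO[C@H]2c2ccc(O[Si](C)(C)C(C)(C)C)cc2)cc1
F9 | step 14 | (S)-[4-(tert-butyldimethylsilyloxy)phenyl][(2R,3S,5R)-2-[4-(tert-butyldimethylsilyloxy)phenyl]-3-{(E)-3-[4-(tert-butyldimethylsilyloxy)phenyl]prop-2-en-1-yl}oxan-5-yl]methanol | CC(C)(C)[Si](C)(C)Oc1ccc(/C=C/C[C@H]2C[C@@H]([C@H](O)c3ccc(O[Si](C)(C)C(C)(C)C)cc3)CO[C@H]2c2ccc(O[Si](C)(C)C(C)(C)C)cc2)cc1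
F10 | step 14 | [4-(tert-butyldimethylsilyloxy)phenyl][(2R,3S,5R)-2-[4-(tert-butyldimethylsilyloxy)phenyl]-3-{(E)-3-[4-(tert-butyldimethylsilyloxy)phenyl]prop-2-en-1-yl}oxan-5-yl]methanone | CC(C)(C)[Si](C)(C)Oc1ccc(/C=C/C[C@H]2C[C@@H](C(=O)c3ccc(O[Si](C)(C)C(C)(C)C)cc3)CO[C@H]2c2ccc(O[Si](C)(C)C(C)(C)C)cc2)cc1
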